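## Retrosynthetic overview

1. Target 25 ⇐ desilylation of 24 ⇐ acid-triggered double cyclisation of tetraol 23; both tetrahydrofuran rings of the furofuran form last, in one step.
2. 23 ⇐ trans-selective aldol of γ-lactone 21 with dihydrobenzofuran aldehyde 12, then ozonolysis and hydride reduction.
3. 12 ⇐ Mitsunobu closure (inversion, gives 2,3-cis) of syn alcohol 10 ⇐ [2,3]-Wittig rearrangement of (Z)-allyl benzyl ether 9; this key step forms the C2–C3 bond and sets both ring stereocentres.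
4. 21 ⇐ Johnson–Claisen rearrangement of (S,Z)-allylic alcohol 17 (sets the bridgehead carbon), ozonolysis, lactonisation.
5. Ring order: dihydrobenzofuran (step 8), then a sacrificial γ-lactone (step 13), then both furofuran rings (step 16). (S)-But-3-yn-2-ol, used as its TMS ether 4, supplies the chirality of both halves.

Assumption: the target is made exactly as drawn, i.e. with the 2,3-cis (2S,3S)-dihydrobenzofuran and the (1R,2S,5R,6S)-furofuran, and (S)-but-3-yn-2-ol is taken as a cheap commercial single enantiomer.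

## Route

Step 1
Reactants: 1 vanillin
Product: 2 3-methoxy-4-(triisopropylsilyloxy)benzaldehyde
Conditions: TIPSCl, imidazole, DMF, rt
Reagents that add atoms: triisopropylsilyl chloride, CC(C)[Si](Cl)(C(C)C)C(C)C
Why: Silyl ether formation protects the phenol as a base-stable, fluoride-labile and only weakly electron-donating group.

Step 2
Reactants: 3 (S)-but-3-yn-2-ol
Product: 4 (S)-(but-3-yn-2-yloxy)trimethylsilane
Conditions: HMDS (0.55 equiv), TMSOTf (1 mol%), CH2Cl2, rt; fractional distillation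
Reagents that add atoms: hexamethyldisilazane, C[Si](C)(C)N[Si](C)(C)C
Why: Acid-catalysed O-silylation with HMDS gives the volatile TMS ether without touching the carbinol stereocentre; one distilled batch feeds both step 3 and step 10.

Step 3
Reactants: 2 3-methoxy-4-(triisopropylsilyloxy)benzaldehyde; 4 (S)-(but-3-yn-2-yloxy)trimethylsilane
Product: 5 (S)-triisopropyl{2-methoxy-4-[(but-3-yn-2-yloxy)methyl]phenoxy}silane
Conditions: Et3SiH (1.2 equiv), TMSOTf (10 mol%), CH2Cl2, −78 → −40 °C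
Reagents that add atoms: none
Why: Lewis-acid-catalysed reductive etherification (silyl ether plus aldehyde gives an oxocarbenium ion that Et3SiH reduces) makes the benzyl ether without breaking the C–O bond at the carbinol stereocentre.

Step 4
Reactants: 6 5-iodovanillin
Product: 7 4-(1,3-dioxolan-2-yl)-2-iodo-6-methoxyphenol
Conditions: ethylene glycol, TsOH (cat.), toluene, reflux, Dean–Stark
Reagents that add atoms: ethylene glycol, OCCO
Why: Acetalisation masks the aldehyde against n-BuLi in step 7.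

Step 5
Reactants: 7 4-(1,3-dioxolan-2-yl)-2-iodo-6-methoxyphenol; 5 (S)-triisopropyl{2-methoxy-4-[(but-3-yn-2-yloxy)methyl]phenoxy}silane
Product: 8 4-(1,3-dioxolan-2-yl)-2-methoxy-6-[(3S)-3-{[3-methoxy-4-(triisopropylsilyloxy)benzyl]oxy}but-1-yn-1-yl]phenol
Conditions: PdCl2(PPh3)2 (2 mol%), CuI (4 mol%), Et3N, THF, rt
Reagents that add atoms: none
Why: Sonogashira coupling at the aryl iodide; running it at room temperature should keep the free o-alkynylphenol from cyclising to a benzofuran.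

Step 6
Reactants: 8 4-(1,3-dioxolan-2-yl)-2-methoxy-6-[(3S)-3-{[3-methoxy-4-(triisopropylsilyloxy)benzyl]oxy}but-1-yn-1-yl]phenol
Product: 9 4-(1,3-dioxolan-2-yl)-2-methoxy-6-[(1Z,3S)-3-{[3-methoxy-4-(triisopropylsilyloxy)benzyl]oxy}but-1-en-1-yl]phenol
Conditions: H2 (1 atm), Lindlar catalyst, quinoline, EtOAc, rt
Reagents that add atoms: none
Why: Lindlar cis-semihydrogenation gives the Z-alkene that the syn-selective rearrangement needs.

Step 7
Reactants: 9 4-(1,3-dioxolan-2-yl)-2-methoxy-6-[(1Z,3S)-3-{[3-methoxy-4-(triisopropylsilyloxy)benzyl]oxy}but-1-en-1-yl]phenol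
Product: 10 (1R,2R,3E)-2-[5-(1,3-dioxolan-2-yl)-2-hydroxy-3-methoxyphenyl]-1-[3-methoxy-4-(triisopropylsilyloxy)phenyl]pent-3-en-1-ol
Conditions: n-BuLi (2.3 equiv), THF, −78 → −30 °C; aq. NH4Cl
Reagents that add atoms: none
Why: [2,3]-Wittig rearrangement of the phenoxide/benzylic carbanion goes suprafacially through an envelope transition state with the carbinol methyl pseudo-equatorial and the aryl group exo, so the (S)-C–O centre is traded for the new C–C bond and the Z-alkene gives the syn (1R,2R) alcohol with an E-propenyl group.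

Step 8
Reactants: 10 (1R,2R,3E)-2-[5-(1,3-dioxolan-2-yl)-2-hydroxy-3-methoxyphenyl]-1-[3-methoxy-4-(triisopropylsilyloxy)phenyl]pent-3-en-1-ol
Product: 12 (2S,3R)-7-methoxy-2-[3-methoxy-4-(triisopropylsilyloxy)phenyl]-3-[(E)-prop-1-en-1-yl]-2,3-dihydrobenzofuran-5-carbaldehyde, via cis-dihydrobenzofuran acetal 11 (not isolated)
Conditions: PPh3, DIAD, toluene, 0 °C; then 1 M HCl, THF, rt
Reagents that add atoms: water, O
Why: Intramolecular Mitsunobu etherification (5-exo-tet SN2 by the phenol) inverts the benzylic carbinol, turning the syn alcohol into the 2,3-cis ring with C2 = S, and dilute acid then hydrolyses the acetal.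

Step 9
Reactants: 13 syringaldehyde
Product: 14 3,5-dimethoxy-4-(triisopropylsilyloxy)benzaldehyde
Conditions: TIPSCl, imidazole, DMF, 50 °C
Reagents that add atoms: triisopropylsilyl chloride, CC(C)[Si](Cl)(C(C)C)C(C)C
Why: Silyl ether formation protects the hindered phenol for the organolithium, enolate and ozonolysis steps.

Step 10
Reactants: 4 (S)-(but-3-yn-2-yloxy)trimethylsilane; 14 3,5-dimethoxy-4-(triisopropylsilyloxy)benzaldehyde
Product: 16 (2S)-5-(tert-butyldimethylsilyloxy)-5-[3,5-dimethoxy-4-(triisopropylsilyloxy)phenyl]pent-3-yn-2-ol (both C5 epimers), via bis-silyl ether 15 (not isolated)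
Conditions: 4, n-BuLi (1.05 equiv), THF, −78 °C; 14; TBSOTf (1.1 equiv), −78 → 0 °C; then citric acid, MeOH, 0 °C
Reagents that add atoms: tert-butyldimethylsilyl triflate, CC(C)(C)[Si](C)(C)OS(=O)(=O)C(F)(F)F
Why: Acetylide addition to the aldehyde followed by in situ TBS trapping of the new benzylic alkoxide, then selective acidic methanolysis of the much more labile TMS ether; the new benzylic centre forms unselectively and is reset in step 16.

Step 11
Reactants: 16 (2S)-5-(tert-butyldimethylsilyloxy)-5-[3,5-dimethoxy-4-(triisopropylsilyloxy)phenyl]pent-3-yn-2-ol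
Product: 17 (2S,3Z)-5-(tert-butyldimethylsilyloxy)-5-[3,5-dimethoxy-4-(triisopropylsilyloxy)phenyl]pent-3-en-2-ol (both C5 epimers)
Conditions: H2 (1 atm), Lindlar catalyst, quinoline, EtOAc, rt
Reagents that add atoms: none
Why: Lindlar cis-semihydrogenation gives the Z-allylic alcohol, the geometry that makes chirality transfer in the next step essentially complete.

Step 12
Reactants: 17 (2S,3Z)-5-(tert-butyldimethylsilyloxy)-5-[3,5-dimethoxy-4-(triisopropylsilyloxy)phenyl]pent-3-en-2-ol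
Product: 19 ethyl (3R,4E)-3-{(tert-butyldimethylsilyloxy)[3,5-dimethoxy-4-(triisopropylsilyloxy)phenyl]methyl}hex-4-enoate, via ketene acetal 18 (not isolated)
Conditions: MeC(OEt)3 (8 equiv), EtCO2H (5 mol%), xylene, 135 °C, EtOH distilled off
Reagents that add atoms: triethyl orthoacetate, CCOC(C)(OCC)OCC
Why: Johnson–Claisen [3,3] rearrangement; allylic 1,3-strain from the Z-alkene forces the carbinol methyl pseudo-equatorial, so the (S)-carbinol is transferred to the new (3R) carbon, which becomes furofuran C5.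

Step 13
Reactants: 19 ethyl (3R,4E)-3-{(tert-butyldimethylsilyloxy)[3,5-dimethoxy-4-(triisopropylsilyloxy)phenyl]methyl}hex-4-enoate
Product: 21 (4R)-4-{(tert-butyldimethylsilyloxy)[3,5-dimethoxy-4-(triisopropylsilyloxy)phenyl]methyl}dihydrofuran-2(3H)-one, via hydroxy ester 20 (not isolated)
Conditions: O3, CH2Cl2–MeOH, −78 °C; NaBH4, −78 → 0 °C; then PPTS (cat.), CH2Cl2, rt
Reagents that add atoms: ozone, [O-][O+]=O
Why: Ozonolysis with reductive work-up turns the propenyl group into CH2OH, which lactonises onto the ester; reducing the ozonide directly avoids holding the epimerisable α-branched aldehyde.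

Step 14
Reactants: 21 (4R)-4-{(tert-butyldimethylsilyloxy)[3,5-dimethoxy-4-(triisopropylsilyloxy)phenyl]methyl}dihydrofuran-2(3H)-one; 12 (2S,3R)-7-methoxy-2-[3-methoxy-4-(triisopropylsilyloxy)phenyl]-3-[(E)-prop-1-en-1-yl]-2,3-dihydrobenzofuran-5-carbaldehyde
Product: 22 (3S,4R)-4-{(tert-butyldimethylsilyloxy)[3,5-dimethoxy-4-(triisopropylsilyloxy)phenyl]methyl}-3-[hydroxy{(2S,3R)-7-methoxy-2-[3-methoxy-4-(triisopropylsilyloxy)phenyl]-3-[(E)-prop-1-en-1-yl]-2,3-dihydrobenzofuran-5-yl}methyl]dihydrofuran-2(3H)-one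
Conditions: LDA (1.05 equiv), THF, −78 °C; then 12, −78 °C; aq. NH4Cl
Reagents that add atoms: none
Why: Lactone enolate aldol addition occurs anti to the C4 substituent, giving the 3,4-trans lactone (C3 = S, the second bridgehead); the new carbinol epimers are reset in step 16.

Step 15
Reactants: 22 the (3S,4R)-3,4-trans aldol adduct of 21 and 12
Product: 23 (2R,3R)-2-[hydroxy{(2S,3S)-3-(hydroxymethyl)-7-methoxy-2-[3-methoxy-4-(triisopropylsilyloxy)phenyl]-2,3-dihydrobenzofuran-5-yl}methyl]-3-{(tert-butyldimethylsilyloxy)[3,5-dimethoxy-4-(triisopropylsilyloxy)phenyl]methyl}butane-1,4-diol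
Conditions: O3, CH2Cl2–MeOH, −78 °C; then LiBH4, THF, −78 °C → rt
Reagents that add atoms: ozone, [O-][O+]=O
Why: Ozonolysis with in situ hydride reduction converts the propenyl group on the cis-dihydrobenzofuran straight to CH2OH, so C3 is not left as an epimerisable aldehyde, while LiBH4 also opens the lactone to the 1,4-diol.

Step 16
Reactants: 23 the (2R,3R)-tetraol mono-TBS ether from step 15
Product: 24 bis-O-triisopropylsilyl ether of the target, (1R,2S,5R,6S)-6-[3,5-dimethoxy-4-(triisopropylsilyloxy)phenyl]-2-{(2S,3S)-3-(hydroxymethyl)-7-methoxy-2-[3-methoxy-4-(triisopropylsilyloxy)phenyl]-2,3-dihydrobenzofuran-5-yl}-3,7-dioxabicyclo[3.3.0]octane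
Conditions: CSA (0.2 equiv), CH2Cl2, 0 °C → rt; Et3N quench at full conversion
Reagents that add atoms: none
Why: Acid-triggered double SN1 cyclisation (each benzylic cation is captured by a primary alcohol in a kinetic 2,3-trans closure) should give the exo,exo-diaryl furofuran whatever the configuration of the two benzylic carbinols, so C2 and C6 are set by the (1R,5R) bridgeheads, and the acid is mild enough to leave the cis-dihydrobenzofuran ether intact.

Step 17
Reactants: 24 bis-O-triisopropylsilyl ether of the target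
Product: 25 target, (1R,2S,5R,6S)-6-(4-hydroxy-3,5-dimethoxyphenyl)-2-[(2S,3S)-2-(4-hydroxy-3-methoxyphenyl)-3-(hydroxymethyl)-7-methoxy-2,3-dihydrobenzofuran-5-yl]-3,7-dioxabicyclo[3.3.0]octane
Conditions: TBAF (2.4 equiv), AcOH (2.4 equiv), THF, 0 °C
Reagents that add atoms: none
Why: Buffered fluoride desilylation frees both phenols under near-neutral conditions that do not open the cis-dihydrobenzofuran or the furofuran through quinone methides.

## Compound list

1 | vanillin | COc1cc(C=O)ccc1O | starting material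
2 | 3-methoxy-4-(triisopropylsilyloxy)benzaldehyde | COc1cc(C=O)ccc1O[Si](C(C)C)(C(C)C)C(C)C | intermediate
3 | (S)-but-3-yn-2-ol | C[C@H](O)C#C | starting material
4 | (S)-(but-3-yn-2-yloxy)trimethylsilane | C[C@H](O[Si](C)(C)C)C#C | intermediate
5 | (S)-triisopropyl{2-methoxy-4-[(but-3-yn-2-yloxy)methyl]phenoxy}silane | C[C@H](OCc1ccc(O[Si](C(C)C)(C(C)C)C(C)C)c(OC)c1)C#C | intermediate
6 | 5-iodovanillin | COc1cc(C=O)cc(I)c1O | starting material
7 | 4-(1,3-dioxolan-2-yl)-2-iodo-6-methoxyphenol | COc1cc(C2OCCO2)cc(I)c1O | intermediate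
8 | 4-(1,3-dioxolan-2-yl)-2-methoxy-6-[(3S)-3-{[3-methoxy-4-(triisopropylsilyloxy)benzyl]oxy}but-1-yn-1-yl]phenol | COc1cc(C2OCCO2)cc(C#C[C@H](C)OCc2ccc(O[Si](C(C)C)(C(C)C)C(C)C)c(OC)c2)c1O | intermediate
9 | 4-(1,3-dioxolan-2-yl)-2-methoxy-6-[(1Z,3S)-3-{[3-methoxy-4-(triisopropylsilyloxy)benzyl]oxy}but-1-en-1-yl]phenol | COc1cc(C2OCCO2)cc(/C=C\[C@H](C)OCc2ccc(O[Si](C(C)C)(C(C)C)C(C)C)c(OC)c2)c1O | intermediate
10 | (1R,2R,3E)-2-[5-(1,3-dioxolan-2-yl)-2-hydroxy-3-methoxyphenyl]-1-[3-methoxy-4-(triisopropylsilyloxy)phenyl]pent-3-en-1-ol (syn) | C/C=C/[C@H](c1cc(C2OCCO2)cc(OC)c1O)[C@@H](O)c1ccc(O[Si](C(C)C)(C(C)C)C(C)C)c(OC)c1 | intermediate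
11 | (2S,3R)-5-(1,3-dioxolan-2-yl)-7-methoxy-2-[3-methoxy-4-(triisopropylsilyloxy)phenyl]-3-[(E)-prop-1-en-1-yl]-2,3-dihydrobenzofuran (2,3-cis) | COc1cc([C@H]2Oc3c(OC)cc(C4OCCO4)cc3[C@H]2/C=C/C)ccc1O[Si](C(C)C)(C(C)C)C(C)C | intermediate
12 | (2S,3R)-7-methoxy-2-[3-methoxy-4-(triisopropylsilyloxy)phenyl]-3-[(E)-prop-1-en-1-yl]-2,3-dihydrobenzofuran-5-carbaldehyde (2,3-cis) | COc1cc([C@H]2Oc3c(OC)cc(C=O)cc3[C@H]2/C=C/C)ccc1O[Si](C(C)C)(C(C)C)C(C)C | intermediate
13 | syringaldehyde | COc1cc(C=O)cc(OC)c1O | starting material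
14 | 3,5-dimethoxy-4-(triisopropylsilyloxy)benzaldehyde | COc1cc(C=O)cc(OC)c1O[Si](C(C)C)(C(C)C)C(C)C | intermediate
15 | tert-butyl({(4S)-1-[3,5-dimethoxy-4-(triisopropylsilyloxy)phenyl]-4-(trimethylsilyloxy)pent-2-yn-1-yl}oxy)dimethylsilane (both C1 epimers) | C[C@H](O[Si](C)(C)C)C#CC(O[Si](C)(C)C(C)(C)C)c1cc(OC)c(O[Si](C(C)C)(C(C)C)C(C)C)c(OC)c1 | intermediate
16 | (2S)-5-(tert-butyldimethylsilyloxy)-5-[3,5-dimethoxy-4-(triisopropylsilyloxy)phenyl]pent-3-yn-2-ol (both C5 epimers) | C[C@H](O)C#CC(O[Si](C)(C)C(C)(C)C)c1cc(OC)c(O[Si](C(C)C)(C(C)C)C(C)C)c(OC)c1 | intermediate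
17 | (2S,3Z)-5-(tert-butyldimethylsilyloxy)-5-[3,5-dimethoxy-4-(triisopropylsilyloxy)phenyl]pent-3-en-2-ol (both C5 epimers) | C[C@H](O)/C=C\C(O[Si](C)(C)C(C)(C)C)c1cc(OC)c(O[Si](C(C)C)(C(C)C)C(C)C)c(OC)c1 | intermediate
18 | 1-ethoxyvinyl ether (ketene acetal) of 17, (S,Z) | C=C(OCC)O[C@@H](C)/C=C\C(O[Si](C)(C)C(C)(C)C)c1cc(OC)c(O[Si](C(C)C)(C(C)C)C(C)C)c(OC)c1 | intermediate
19 | ethyl (3R,4E)-3-{(tert-butyldimethylsilyloxy)[3,5-dimethoxy-4-(triisopropylsilyloxy)phenyl]methyl}hex-4-enoate (both benzylic epimers) | CCOC(=O)C[C@H](/C=C/C)C(O[Si](C)(C)C(C)(C)C)c1cc(OC)c(O[Si](C(C)C)(C(C)C)C(C)C)c(OC)c1 | intermediate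
20 | ethyl (3R)-4-(tert-butyldimethylsilyloxy)-4-[3,5-dimethoxy-4-(triisopropylsilyloxy)phenyl]-3-(hydroxymethyl)butanoate | CCOC(=O)C[C@H](CO)C(O[Si](C)(C)C(C)(C)C)c1cc(OC)c(O[Si](C(C)C)(C(C)C)C(C)C)c(OC)c1 | intermediate
21 | (4R)-4-{(tert-butyldimethylsilyloxy)[3,5-dimethoxy-4-(triisopropylsilyloxy)phenyl]methyl}dihydrofuran-2(3H)-one (both benzylic epimers) | O=C1C[C@H](CO1)C(O[Si](C)(C)C(C)(C)C)c1cc(OC)c(O[Si](C(C)C)(C(C)C)C(C)C)c(OC)c1 | intermediate
22 | (3S,4R)-3,4-trans aldol adduct of 21 and 12 (epimers at both carbinol carbons) | O=C1OC[C@H](C(O[Si](C)(C)C(C)(C)C)c2cc(OC)c(O[Si](C(C)C)(C(C)C)C(C)C)c(OC)c2)[C@H]1C(O)c1cc(OC)c2O[C@H](c3ccc(O[Si](C(C)C)(C(C)C)C(C)C)c(OC)c3)[C@H](/C=C/C)c2c1 | intermediate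
23 | (2R,3R)-2-[hydroxy(dihydrobenzofuranyl)methyl]-3-[(silyloxy)(aryl)methyl]butane-1,4-diol with the (2S,3S)-3-(hydroxymethyl)dihydrobenzofuran (epimers at both benzylic carbinol carbons) | OC[C@@H]([C@H](CO)C(O[Si](C)(C)C(C)(C)C)c1cc(OC)c(O[Si](C(C)C)(C(C)C)C(C)C)c(OC)c1)C(O)c1cc(OC)c2O[C@H](c3ccc(O[Si](C(C)C)(C(C)C)C(C)C)c(OC)c3)[C@H](CO)c2c1 | intermediate
24 | bis-O-triisopropylsilyl ether of the target | COc1cc([C@H]2Oc3c(OC)cc([C@H]4OC[C@H]5[C@@H]4CO[C@@H]5c4cc(OC)c(O[Si](C(C)C)(C(C)C)C(C)C)c(OC)c4)cc3[C@H]2CO)ccc1O[Si](C(C)C)(C(C)C)C(C)C | intermediate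
25 | CNP0126146.1 | COc1cc([C@H]2Oc3c(OC)cc([C@H]4OC[C@H]5[C@@H]4CO[C@@H]5c4cc(OC)c(O)c(OC)c4)cc3[C@H]2CO)ccc1O | target

## Step count and risks

Total: 17 steps. Longest linear sequence: 10 steps (1 → 2 → 5 → 8 → 9 → 10 → 12 → 22 → 23 → 24 → 25; steps 1, 3, 5, 6, 7, 8, 14, 15, 16, 17).

**Step 7 ([2,3]-Wittig rearrangement).** The risks are lithiation at the allylic C–H instead of the electron-rich benzylic CH2, and a lower syn:anti ratio with a γ-aryl group. The fallback sets out from 7 and 3 and returns at 10. It makes the same α-alkoxybenzyl-lithium by C–S reductive lithiation instead of C–H deprotonation. Sonogashira coupling of 7 with 3 gives (S)-4-[5-(1,3-dioxolan-2-yl)-2-hydroxy-3-methoxyphenyl]but-3-yn-2-ol F1. Lindlar reduction gives the (S,Z)-allylic alcohol F2. TMSOTf-catalysed condensation of F2 with aldehyde 2 and PhSSiMe3 at −78 °C gives the mixed O,S-acetal F3 (both acetal epimers). MeLi (1 equiv, for the phenol) followed by lithium 4,4′-di-tert-butylbiphenylide at −78 °C cleaves the C–S bond regiospecifically, and the carbanion undergoes the same [2,3]-shift to 10.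

**Step 8 (Mitsunobu closure to the cis ring).** The risk is ionisation of the p-silyloxybenzylic oxyphosphonium (SN1), which would leak to the trans isomer, or elimination. The fallback sets out from 2 and 7 and returns at 11. It forms the C–O bond at the aromatic carbon with retention, on the anti alcohol. Commercial (R)-but-3-en-2-ol (C[C@@H](O)C=C) is silylated as in step 2 to its TMS ether F4 and reductively etherified with 2, as in step 3, to the (R)-allyl benzyl ether F5. Heck coupling with 7 (Pd(OAc)2, Bu4NCl, NaHCO3, DMF) gives the (E)-styrenyl ether F6. [2,3]-Wittig rearrangement of this E-substrate (n-BuLi) gives the anti alcohol F7, which is the C1 epimer of 10; the E → anti selectivity is expected to be lower than Z → syn. Selective phenol triflation (PhNTf2, K2CO3) gives the aryl triflate F8. Pd-catalysed intramolecular aryl C–O coupling (Pd2(dba)3, t-BuXPhos, Cs2CO3, toluene, 60 °C) closes the ring with retention at the carbinol to 11.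

**Step 12 (Johnson–Claisen rearrangement).** The risk is that hot propionic acid ionises the allylic, benzylic silyl ether before the hindered Z-substrate rearranges. The fallback sets out from 17 and returns at 21. It runs the same [3,3] shift as an ester-enolate (Ireland–Claisen) rearrangement under basic conditions at or below room temperature. Acetylation (Ac2O, DMAP, pyridine) gives the allylic acetate F9. LDA with TMSCl/Et3N in THF (−78 °C → rt), then aqueous acid, gives the (3R,4E)-acid F10 with the same chirality transfer. Ozonolysis with NaBH4 work-up gives the hydroxy acid F11, which lactonises on acidification to 21.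

## Further compounds

F1 | step 7 | (S)-4-[5-(1,3-dioxolan-2-yl)-2-hydroxy-3-methoxyphenyl]but-3-yn-2-ol | COc1cc(C2OCCO2)cc(C#C[C@H](C)O)c1O
F2 | step 7 | (S,Z)-4-[5-(1,3-dioxolan-2-yl)-2-hydroxy-3-methoxyphenyl]but-3-en-2-ol | COc1cc(C2OCCO2)cc(/C=C\[C@H](C)O)c1O
F3 | step 7 | 4-(1,3-dioxolan-2-yl)-2-methoxy-6-[(1Z,3S)-3-{[3-methoxy-4-(triisopropylsilyloxy)phenyl](phenylthio)methoxy}but-1-en-1-yl]phenol | COc1cc(C2OCCO2)cc(/C=C\[C@H](C)OC(Sc2ccccc2)c2ccc(O[Si](C(C)C)(C(C)C)C(C)C)c(OC)c2)c1O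
F4 | step 8 | (R)-(but-3-en-2-yloxy)trimethylsilane | C[C@@H](O[Si](C)(C)C)C=C
F5 | step 8 | (R)-triisopropyl{2-methoxy-4-[(but-3-en-2-yloxy)methyl]phenoxy}silane | C[C@@H](OCc1ccc(O[Si](C(C)C)(C(C)C)C(C)C)c(OC)c1)C=C
F6 | step 8 | 4-(1,3-dioxolan-2-yl)-2-methoxy-6-[(1E,3R)-3-{[3-methoxy-4-(triisopropylsilyloxy)benzyl]oxy}but-1-en-1-yl]phenol | COc1cc(C2OCCO2)cc(/C=C/[C@@H](C)OCc2ccc(O[Si](C(C)C)(C(C)C)C(C)C)c(OC)c2)c1O
F7 | step 8 | (1S,2R,3E)-2-[5-(1,3-dioxolan-2-yl)-2-hydroxy-3-methoxyphenyl]-1-[3-methoxy-4-(triisopropylsilyloxy)phenyl]pent-3-en-1-ol (anti) | C/C=C/[C@H](c1cc(C2OCCO2)cc(OC)c1O)[C@H](O)c1ccc(O[Si](C(C)C)(C(C)C)C(C)C)c(OC)c1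
F8 | step 8 | aryl triflate of F7 (phenol O-triflate) | C/C=C/[C@H](c1cc(C2OCCO2)cc(OC)c1OS(=O)(=O)C(F)(F)F)[C@H](O)c1ccc(O[Si](C(C)C)(C(C)C)C(C)C)c(OC)c1
F9 | step 12 | (2S,3Z)-5-(tert-butyldimethylsilyloxy)-5-[3,5-dimethoxy-4-(triisopropylsilyloxy)phenyl]pent-3-en-2-yl acetate | C[C@H](OC(C)=O)/C=C\C(O[Si](C)(C)C(C)(C)C)c1cc(OC)c(O[Si](C(C)C)(C(C)C)C(C)C)c(OC)c1
F10 | step 12 | (3R,4E)-3-{(tert-butyldimethylsilyloxy)[3,5-dimethoxy-4-(triisopropylsilyloxy)phenyl]methyl}hex-4-enoic acid | OC(=O)C[C@H](/C=C/C)C(O[Si](C)(C)C(C)(C)C)c1cc(OC)c(O[Si](C(C)C)(C(C)C)C(C)C)c(OC)c1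
F11 | step 12 | (3R)-4-(tert-butyldimethylsilyloxy)-4-[3,5-dimethoxy-4-(triisopropylsilyloxy)phenyl]-3-(hydroxymethyl)butanoic acid | OC(=O)C[C@H](CO)C(O[Si](C)(C)C(C)(C)C)c1cc(OC)c(O[Si](C(C)C)(C(C)C)C(C)C)c(OC)c1
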